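**Retrosynthetic overview**
- Feature: in the cyclopentane C4–CH2–CH2–Cq–C5, the methyl-bearing quaternary carbon Cq is bonded to the ring-fusion CH (C5) and carries the benzylic carbon Ca as its exocyclic branch. With Ca at the aldehyde level this is a 1-methylcyclopentane-1-carbaldehyde, the pattern a 1-methylcyclohexene oxide leaves on contraction.
- Late disconnections: the two CHO groups (Vilsmeier–Haack), isobutyl (benzylic cation plus methallylsilane, then H2), the oxepane C–O bond (SNAr of the C4 alkoxide on an o-fluoroaryl ketone), and Ca–aryl (aryllithium plus aldehyde).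
- Key disconnection: Cq–C5, formed by a Li+-chelation-controlled Meinwald contraction of the β-epoxide of a 6-6-3 cis-octalinol.
- Octalinol: caran-4-one plus allyl (at C5) plus 3-methylbut-3-enyl (at C4), then allyl-to-propenyl shift and RCM. The caranone comes from (S)-carvone by cyclopropane closure and Wharton transposition.
- Ring order: ring A (carvone), cyclopropane, ring B (RCM), oxirane, cyclopentane (contraction of ring B), oxepane.

Key step: step 12

Labels: ring A is numbered as carane (C1 and C6 cyclopropane CH, C7 CMe2, C3 CHMe, C4 oxygenated carbon, C5 ring-fusion CH). Cq is the methyl-bearing quaternary carbon. Ca is in turn the epoxide CH, the CHO carbon and the benzylic CH. β is the face of ring A that carries C7; α is the other face.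

Remark: the cyclopropane carbons of the target have the configuration opposite to natural (+)-3-carene, so the carane ketone is derived from (S)-carvone.

**Step 1**
Reactants: 1 (S)-(+)-carvone
Product: 2 (5S)-5-(2-chloropropan-2-yl)-2-methylcyclohex-2-en-1-one (carvone hydrochloride)
Conditions: HCl (g), CH2Cl2, 0 °C
Reagents that add atoms: hydrogen chloride, Cl
Why: Markovnikov hydrochlorination protonates only the electron-rich isopropenyl group to the tertiary cation, the enone C=C is deactivated, and the carvone stereocentre is untouched.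

**Step 2**
Reactants: 2 carvone hydrochloride
Product: 3 (1R,6S)-3,7,7-trimethylbicyclo[4.1.0]hept-3-en-2-one (car-3-en-2-one)
Conditions: KOtBu, THF, 0 °C
Reagents that add atoms: none
Why: Intramolecular enolate alkylation (3-exo-tet) of the kinetic α′-enolate on the tertiary chloride closes the cyclopropane, and the new CH (C1) can only be cis-fused, so its configuration follows from the carvone centre (C6).

**Step 3**
Reactants: 3 car-3-en-2-one
Product: 4 3α,4α-epoxycaran-2-one
Conditions: 30% H2O2, NaOH (cat.), MeOH, 0 °C
Reagents that add atoms: hydrogen peroxide, OO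
Why: In this Weitz–Scheffer nucleophilic epoxidation, hydroperoxide adds to C4 on the α face because the endo methyl of C7 covers the β face.

**Step 4**
Reactants: 4 3α,4α-epoxycaran-2-one
Product: 6 (1R,4S,6S)-3,7,7-trimethylbicyclo[4.1.0]hept-2-en-4-ol (car-2-en-4α-ol), via epoxy hydrazone 5 (not isolated)
Conditions: N2H4·H2O, AcOH (cat.), MeOH, 0 °C → rt
Reagents that add atoms: none
Why: In the Wharton transposition the hydrazone opens the oxirane at C3 and loses N2, moving oxygen from C2 to C4 with the C4–O bond (α) retained; opening of the cyclopropane would require a strained cyclic allene and is not expected.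

**Step 5**
Reactants: 6 car-2-en-4α-ol
Product: 7 (1R,3S,4S,6S)-3,7,7-trimethylbicyclo[4.1.0]heptan-4-ol (3β-methyl 4α-ol)
Conditions: H2 (1 atm), PtO2 (cat.), EtOAc, rt
Reagents that add atoms: none
Why: Heterogeneous syn hydrogenation delivers H2 to the open, hydroxyl-bearing α face, so C3–H becomes α and the methyl β (the cis-carane outcome known for 2-carenes), and platinum is used because palladium tends to open vinylcyclopropanes.

**Step 6**
Reactants: 7 caran-4α-ol
Product: 8 (1R,3S,6S)-3,7,7-trimethylbicyclo[4.1.0]heptan-4-one (3β-methyl)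
Conditions: Dess–Martin periodinane, CH2Cl2, 0 °C → rt
Reagents that add atoms: none
Why: Dess–Martin oxidation is base-free, so the epimerisable C3 centre next to the new ketone should be preserved.

**Step 7**
Reactants: 8 caran-4-one; 9 allyl bromide
Product: 11 5α-allylcaran-4-one (C3 methyl β; allyl trans to the cyclopropane), via lithium enolate 10 (not isolated)
Conditions: LDA, THF, −78 °C; then 9, DMPU, −78 → −30 °C
Reagents that add atoms: allyl bromide (9), C=CCBr
Why: In this kinetic enolate alkylation LDA removes a C5 methylene proton rather than the C3 methine, and the electrophile enters on the α face because the endo methyl of C7 shields the β face, which sets C5.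

**Step 8**
Reactants: 11 5α-allylcaran-4-one; 12 4-bromo-2-methylbut-1-ene
Product: 14 5α-allyl-4α-(3-methylbut-3-enyl)caran-4β-ol, via 3-methylbut-3-enylmagnesium bromide 13 (not isolated)
Conditions: 12, Mg, THF, rt; LaCl3·2LiCl, then 11, THF, −78 → 0 °C; H2O
Reagents that add atoms: 4-bromo-2-methylbut-1-ene (12), CC(=C)CCBr
Why: The lanthanide salt in this Grignard 1,2-addition suppresses enolisation and reduction of the doubly α-branched ketone, and the nucleophile comes from the α face because a β trajectory runs into the endo methyl of C7, which sets C4 with OH β and both side chains α.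

**Step 9**
Reactants: 14 allyl dienol
Product: 15 4α-(3-methylbut-3-enyl)-5α-[(E)-prop-1-enyl]caran-4β-ol
Conditions: RuHCl(CO)(PPh3)3 (5 mol %), toluene, 80 °C
Reagents that add atoms: none
Why: Ru–H catalysed alkene isomerisation (hydrometalation then β-hydride elimination) moves the monosubstituted allyl double bond by one position, the 1,1-disubstituted alkene inserts far more slowly, and no stereocentre is touched.

**Step 10**
Reactants: 15 propenyl dienol
Product: 16 cis-octalinol (ring B: C4–CH2–CH2–Cq(CH3)=CaH–C5; C4–OH and C5–H β)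
Conditions: Grubbs II (5 mol %), CH2Cl2, 40 °C
Reagents that add atoms: none
Why: Ring-closing metathesis of the two cis (α) side chains forms an unstrained trisubstituted cyclohexene and is driven by loss of propene.

**Step 11**
Reactants: 16 cis-octalinol
Product: 17 β-epoxy cis-octalinol (oxirane oxygen on Cq and Ca β, cis to C4–OH and C5–H)
Conditions: mCPBA, CH2Cl2, 0 °C
Reagents that add atoms: 3-chloroperoxybenzoic acid, OOC(=O)c1cccc(Cl)c1
Why: In this Prilezhaev epoxidation the β face is the convex face of the cis-octalin (a ring-A carbon is always axial on the α face of ring B) and also carries the hydrogen-bonding homoallylic OH, so both effects place oxygen β and set Cq and Ca.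

**Step 12**
Reactants: 17 β-epoxy cis-octalinol
Product: 18 cis-hydrindane hydroxy aldehyde (Cq: CHO β and CH3 α; C4–OH and C5–H β; open form)
Conditions: anhydrous LiClO4 (5 M in Et2O), rt
Reagents that add atoms: none
Why: Li+ is bound by the epoxide oxygen and the cis (β) C4 hydroxyl together, which is possible only in the ring-B half-chair that holds C4–OH axial, and in this half-chair the tertiary Cq–O bond is pseudo-equatorial and antiperiplanar to the ring bond Ca–C5. As Cq–O ionises, C5 shifts from Ca to Cq and the oxygen left on Ca becomes the formyl oxygen, a Meinwald (semipinacol) rearrangement whose closest known cases are the LiClO4- and ZnBr2-promoted contractions of 1-methylcyclohexene oxides to 1-methylcyclopentanecarbaldehydes and the Li+-chelation control of cis-4-alkoxycyclohexene oxides. The cyclopentane C4–CH2–CH2–Cq–C5 is closed by this 1,2-alkyl shift, that is by six-to-five ring contraction and not by an exo or endo cyclisation. Cq, the only new stereocentre, is set by inversion because C5 enters anti to the departing β oxygen, so CHO ends β (cis to OH) and CH3 α, while C5 migrates with retention and keeps the cis ring fusion. The step needs carbon over hydride migration: the other half-chair, which a silyl ether bound to a bulky monodentate Lewis acid would populate, aligns Ca–H with the breaking bond and leads to the decalone, so the hydroxyl is left free as the second donor, and the cyclopropyl group on C5 adds migratory aptitude. The syn hydroxyl cannot open the epoxide because it cannot reach the rear side of either C–O bond, and perchlorate is non-nucleophilic.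

**Step 13**
Reactants: 19 5-fluorobenzene-1,3-diol
Product: 20 1,3-bis(benzyloxy)-5-fluorobenzene
Conditions: BnBr, K2CO3, DMF, rt
Reagents that add atoms: benzyl bromide, BrCc1ccccc1
Why: Williamson etherification installs benzyl groups that can later be removed by hydrogenolysis, which avoids a Lewis-acid demethylation that would endanger the tertiary aryl ether and the cyclopropane.

**Step 14**
Reactants: 20 1,3-bis(benzyloxy)-5-fluorobenzene
Product: 21 1,5-bis(benzyloxy)-2-bromo-3-fluorobenzene
Conditions: NBS, MeCN, 0 °C
Reagents that add atoms: N-bromosuccinimide, O=C1CCC(=O)N1Br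
Why: Electrophilic aromatic bromination goes para to one benzyloxy group and ortho to the small fluorine, not into the crowded site between the two ethers, which fixes the metalation site unambiguously.

**Step 15**
Reactants: 18 hydroxy aldehyde; 21 aryl bromide
Product: 23 benzylic diol (Ca carbinol as a mixture of epimers), via 2-fluoroaryllithium 22 (not isolated)
Conditions: 21 (2.5 equiv), n-BuLi, THF, −78 °C; then 18, −78 °C; H2O at −78 °C
Reagents that add atoms: 1,5-bis(benzyloxy)-2-bromo-3-fluorobenzene (21), Fc1cc(OCc2ccccc2)cc(OCc2ccccc2)c1Br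
Why: Br/Li exchange followed by 1,2-addition works because one equivalent of aryllithium deprotonates the OH and a second adds to the non-enolisable neopentyl aldehyde; −78 °C prevents benzyne formation, and the new carbinol centre is erased in step 16.

**Step 16**
Reactants: 23 benzylic diol
Product: 24 hydroxy aryl ketone
Conditions: TPAP (5 mol %), NMO, 4 Å MS, CH2Cl2, rt
Reagents that add atoms: none
Why: Ley–Griffith oxidation under non-acidic conditions oxidises only the secondary benzylic alcohol, leaves the tertiary alcohol alone, and avoids ionising the electron-rich carbinol.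

**Step 17**
Reactants: 24 hydroxy aryl ketone
Product: 26 bridged benzoxepinone (ring O–C4–C5–Cq–Ca(=O)–C(aryl)–C(aryl)), via potassium alkoxide 25 (not isolated)
Conditions: KHMDS, THF–DMF, 0 → 60 °C
Reagents that add atoms: none
Why: In this intramolecular SNAr the C4 alkoxide, held cis-1,3 to the aroyl group on the cyclopentane, adds to the C–F carbon ortho to the ketone, which accepts the Meisenheimer charge; both benzyloxy groups are meta to the reacting carbon, fluoride is expelled, and no stereocentre is formed.

**Step 18**
Reactants: 26 bridged benzoxepinone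
Product: 27 benzoxepinol (Ca carbinol; configuration irrelevant)
Conditions: LiAlH4, THF, 0 °C → rt; basic work-up
Reagents that add atoms: none
Why: Hydride reduction of the only reducible group gives a carbinol whose configuration does not matter, since it is ionised in the next step.

**Step 19**
Reactants: 27 benzoxepinol; 28 methallyltrimethylsilane
Product: 29 methallyl benzoxepane (methallyl on the face of Ca turned to C5–H; Ca–H turned to the CH2CH2 bridge)
Conditions: 28, InCl3 (10 mol %), CH2Cl2, 0 °C
Reagents that add atoms: methallyltrimethylsilane (28), CC(=C)C[Si](C)(C)C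
Why: In this Lewis-acid catalysed Hosomi–Sakurai-type benzylic allylation the trialkoxybenzyl cation has no β-hydrogen to lose, and it should be attacked on the exo-like face flanked only by C5–H of the one-carbon bridge rather than on the face facing the inward hydrogens of the CH2CH2 bridge, which sets Ca.

**Step 20**
Reactants: 29 methallyl benzoxepane
Product: 30 isobutyl resorcinol (both phenols free)
Conditions: H2 (1 atm), 10% Pd/C, EtOAc–MeOH, rt
Reagents that add atoms: none
Why: One catalytic hydrogenation saturates the 1,1-disubstituted alkene to isobutyl and hydrogenolyses both benzyl ethers, while the isolated cyclopropane and the non-benzylic tertiary alkyl aryl ether should survive at 1 atm.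

**Step 21**
Reactants: 30 isobutyl resorcinol
Product: 32 CNP0202714.1 (target), via bis(iminium) salt 31 (not isolated)
Conditions: POCl3, DMF, EtOAc, 0 °C → rt; then H2O, 40 °C
Reagents that add atoms: N,N-dimethylformamide, CN(C)C=O; water, O
Why: Double Vilsmeier–Haack formylation, as used for diformylphloroglucinols, fills the only two free ring positions, each ortho or para to three oxygens, and the DMF-buffered medium spares the cyclopropane and the tertiary ether.

**Compound list**
1 | (S)-(+)-carvone | CC1=CC[C@@H](CC1=O)C(C)=C | starting material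
2 | (5S)-5-(2-chloropropan-2-yl)-2-methylcyclohex-2-en-1-one | CC1=CC[C@@H](CC1=O)C(C)(C)Cl | intermediate
3 | (1R,6S)-car-3-en-2-one | CC1=CC[C@H]2[C@@H](C1=O)C2(C)C | intermediate
4 | 3α,4α-epoxycaran-2-one | O1[C@H]2C[C@H]3[C@@H](C(=O)[C@@]12C)C3(C)C | intermediate
5 | hydrazone of 4 | O1[C@H]2C[C@H]3[C@@H](C(=NN)[C@@]12C)C3(C)C | intermediate
6 | (1R,4S,6S)-car-2-en-4-ol | O[C@H]1C[C@H]2[C@@H](C=C1C)C2(C)C | intermediate
7 | (1R,3S,4S,6S)-caran-4-ol | O[C@H]1C[C@H]2[C@@H](C[C@@H]1C)C2(C)C | intermediate
8 | (1R,3S,6S)-caran-4-one | O=C1C[C@H]2[C@@H](C[C@@H]1C)C2(C)C | intermediate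
9 | allyl bromide | C=CCBr | starting material
10 | lithium C4–C5 enolate of 8 | [Li]OC1=C[C@H]2[C@@H](C[C@@H]1C)C2(C)C | intermediate
11 | 5α-allylcaran-4-one | O=C1[C@@H](CC=C)[C@H]2[C@@H](C[C@@H]1C)C2(C)C | intermediate
12 | 4-bromo-2-methylbut-1-ene | CC(=C)CCBr | starting material
13 | 3-methylbut-3-enylmagnesium bromide | CC(=C)CC[Mg]Br | intermediate
14 | 5α-allyl-4α-(3-methylbut-3-enyl)caran-4β-ol | O[C@]1(CCC(C)=C)[C@@H](CC=C)[C@H]2[C@@H](C[C@@H]1C)C2(C)C | intermediate
15 | 4α-(3-methylbut-3-enyl)-5α-[(E)-prop-1-enyl]caran-4β-ol | O[C@]1(CCC(C)=C)[C@@H](/C=C/C)[C@H]2[C@@H](C[C@@H]1C)C2(C)C | intermediate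
16 | cis-octalinol | O[C@]12CCC(C)=C[C@H]1[C@H]1[C@@H](C[C@@H]2C)C1(C)C | intermediate
17 | β-epoxy cis-octalinol (key-step precursor) | O[C@]12CC[C@]3(C)O[C@@H]3[C@H]1[C@H]1[C@@H](C[C@@H]2C)C1(C)C | intermediate
18 | cis-hydrindane hydroxy aldehyde (key-step product) | O[C@]12CC[C@](C)(C=O)[C@H]1[C@H]1[C@@H](C[C@@H]2C)C1(C)C | intermediate
19 | 5-fluorobenzene-1,3-diol | Oc1cc(O)cc(F)c1 | starting material
20 | 1,3-bis(benzyloxy)-5-fluorobenzene | Fc1cc(OCc2ccccc2)cc(OCc2ccccc2)c1 | intermediate
21 | 1,5-bis(benzyloxy)-2-bromo-3-fluorobenzene | Fc1cc(OCc2ccccc2)cc(OCc2ccccc2)c1Br | intermediate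
22 | 2,4-bis(benzyloxy)-6-fluorophenyllithium | [Li]c1c(F)cc(OCc2ccccc2)cc1OCc1ccccc1 | intermediate
23 | benzylic diol (Ca epimers) | O[C@]12CC[C@](C)(C(O)c3c(F)cc(OCc4ccccc4)cc3OCc3ccccc3)[C@H]1[C@H]1[C@@H](C[C@@H]2C)C1(C)C | intermediate
24 | hydroxy aryl ketone | O[C@]12CC[C@](C)(C(=O)c3c(F)cc(OCc4ccccc4)cc3OCc3ccccc3)[C@H]1[C@H]1[C@@H](C[C@@H]2C)C1(C)C | intermediate
25 | potassium alkoxide of 24 | [K]O[C@]12CC[C@](C)(C(=O)c3c(F)cc(OCc4ccccc4)cc3OCc3ccccc3)[C@H]1[C@H]1[C@@H](C[C@@H]2C)C1(C)C | intermediate
26 | bridged benzoxepinone | O=C1c2c(OCc3ccccc3)cc(OCc3ccccc3)cc2O[C@]23CC[C@@]1(C)[C@H]2[C@H]1[C@@H](C[C@@H]3C)C1(C)C | intermediate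
27 | benzoxepinol (Ca unspecified) | OC1c2c(OCc3ccccc3)cc(OCc3ccccc3)cc2O[C@]23CC[C@@]1(C)[C@H]2[C@H]1[C@@H](C[C@@H]3C)C1(C)C | intermediate
28 | methallyltrimethylsilane | CC(=C)C[Si](C)(C)C | starting material
29 | methallyl benzoxepane | CC(=C)C[C@H]1c2c(OCc3ccccc3)cc(OCc3ccccc3)cc2O[C@]23CC[C@@]1(C)[C@H]2[C@H]1[C@@H](C[C@@H]3C)C1(C)C | intermediate
30 | isobutyl resorcinol | CC(C)C[C@H]1c2c(O)cc(O)cc2O[C@]23CC[C@@]1(C)[C@H]2[C@H]1[C@@H](C[C@@H]3C)C1(C)C | intermediate
31 | bis(dimethyliminium) dichloride | CC(C)C[C@H]1c2c(O)c(C=[N+](C)C)c(O)c(C=[N+](C)C)c2O[C@]23CC[C@@]1(C)[C@H]2[C@H]1[C@@H](C[C@@H]3C)C1(C)C.[Cl-].[Cl-] | intermediate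
32 | CNP0202714.1 | CC(C)C[C@H]1c2c(O)c(C=O)c(O)c(C=O)c2O[C@]23CC[C@@]1(C)[C@H]2[C@H]1[C@@H](C[C@@H]3C)C1(C)C | target

**Step count**
Total steps: 21. Longest linear sequence: 19 (steps 1–12 and 15–21).

**Steps most likely to fail**

Step 12. Ionisation by Li+ may be too slow, or the epoxide may react through the unchelated half-chair, so that hydride migrates instead of carbon.

The fallback runs from 16 back to 18. It is a stepwise halohydrin semipinacol on the opposite epoxide, in which a hydride shift has no aligned pathway.
- The hydroxyl of 16 is silylated (TESOTf, 2,6-lutidine) to the octalin triethylsilyl ether F1.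
- NBS in aqueous DME should give the bromohydrin F2 (Ca–Br β, Cq–OH α), which K2CO3 in MeOH closes to the α-epoxide F3.
- LiBr·HMPA in hot toluene opens F3 at the tertiary carbon from the open β face to the bromo alkoxide F4 (Cq–Br β, Ca–OLi α).
- The diaxial form of F4 can only return to F3. Its diequatorial form has Cq–Br antiperiplanar to Ca–C5 and contracts to the silyl-protected aldehyde F5.
- The leaving group is again β, so Cq has the same configuration as in 18. TBAF then gives 18.

Step 17. The aroyl group is twisted out of the arene plane by its two ortho substituents and the quaternary neighbour. Activation of C–F may therefore be insufficient, while reversible addition of the alkoxide to the ketone opens a path to loss of the aryl group by C–C cleavage.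

The fallback runs from 18 back to 26. It forms the C–O bond by copper catalysis instead of addition–elimination.
- Commercial 1,3-bis(benzyloxy)-5-bromobenzene is iodinated (NIS) to 1,5-bis(benzyloxy)-3-bromo-2-iodobenzene F6.
- Selective I/Mg exchange (iPrMgCl·LiCl, −20 °C) gives the 2-bromoarylmagnesium chloride F7, which adds to 18 to give the bromo diol F8.
- TPAP/NMO gives the bromo hydroxy ketone F9.
- An Ullmann-type intramolecular O-arylation (CuI, 1,10-phenanthroline, Cs2CO3, toluene, 110 °C) closes the ether to 26.

Step 19. Facial selectivity of the attack on the benzylic cation may be poor or reversed if the flexible seven-membered ring tilts the arene toward C5–H.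

The fallback runs from 26 back to 29 and reverses the order in which carbon and hydrogen are introduced.
- Methallylmagnesium chloride adds to the ketone of 26 to give the methallyl carbinol F10.
- Ionic deoxygenation (Et3SiH, BF3·OEt2, CH2Cl2, −78 °C) delivers hydride to the same cation face that the carbon nucleophile preferred.
- This places Ca–H toward the CH2CH2 bridge and the methallyl group toward C5–H, as in 29.

**Further compounds**
F1 | step 12 | triethylsilyl ether of octalinol 16 | CC[Si](CC)(CC)O[C@]12CCC(C)=C[C@H]1[C@H]1[C@@H](C[C@@H]2C)C1(C)C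
F2 | step 12 | bromohydrin (Ca–Br β, Cq–OH α) | CC[Si](CC)(CC)O[C@]12CC[C@@](C)(O)[C@H](Br)[C@H]1[C@H]1[C@@H](C[C@@H]2C)C1(C)C
F3 | step 12 | α-epoxide of F1 | CC[Si](CC)(CC)O[C@]12CC[C@@]3(C)O[C@H]3[C@H]1[C@H]1[C@@H](C[C@@H]2C)C1(C)C
F4 | step 12 | lithium alkoxide of the tertiary β-bromide | CC[Si](CC)(CC)O[C@]12CC[C@](C)(Br)[C@@H](O[Li])[C@H]1[C@H]1[C@@H](C[C@@H]2C)C1(C)C
F5 | step 12 | triethylsilyl ether of aldehyde 18 | CC[Si](CC)(CC)O[C@]12CC[C@](C)(C=O)[C@H]1[C@H]1[C@@H](C[C@@H]2C)C1(C)C
F6 | step 17 | 1,5-bis(benzyloxy)-3-bromo-2-iodobenzene | Brc1cc(OCc2ccccc2)cc(OCc2ccccc2)c1I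
F7 | step 17 | 2,4-bis(benzyloxy)-6-bromophenylmagnesium chloride | Cl[Mg]c1c(Br)cc(OCc2ccccc2)cc1OCc1ccccc1
F8 | step 17 | bromo diol (Ca epimers) | O[C@]12CC[C@](C)(C(O)c3c(Br)cc(OCc4ccccc4)cc3OCc3ccccc3)[C@H]1[C@H]1[C@@H](C[C@@H]2C)C1(C)C
F9 | step 17 | bromo hydroxy ketone | O[C@]12CC[C@](C)(C(=O)c3c(Br)cc(OCc4ccccc4)cc3OCc3ccccc3)[C@H]1[C@H]1[C@@H](C[C@@H]2C)C1(C)C
F10 | step 19 | methallyl carbinol (Ca unspecified) | CC(=C)CC1(O)c2c(OCc3ccccc3)cc(OCc3ccccc3)cc2O[C@]23CC[C@@]1(C)[C@H]2[C@H]1[C@@H](C[C@@H]3C)C1(C)C
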